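The route rests on the cyclobutane C3–C4–C5–C6 of the target: C6 is bonded to C3 and C5 and faces C4 across the four-membered ring, while C3, C4 and C5 also belong to the seven-membered ring C1–C2–C3–C4–C5–C10–C11 (labels defined below). A rhodium carbene at C6, carried on C5, is therefore added across a C3=C4 double bond of a cycloheptene. This one operation forms C6–C3 and C6–C4, closes both cyclopropanes of a bicyclo[1.1.0]butane and sets C3, C4 and C6 from C5 alone; the surplus C4–C6 bond is hydrogenolysed afterwards. The precursor is a 1,11-trans-bis(silyloxy)cycloheptene with a C3 methyl, a C4 silyloxymethyl and a tert-butyl diazoacetate carbon (C6) on C5.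

Key step: step 10

Remarks
- Labels: carbons are labelled along the target SMILES and keep their label in every intermediate. C1 and C11 carry the ester oxygens, C2 and C8 are CH2, C3 bears a methyl, C4, C5 and C6 are the cyclobutane CH groups, C7 is the ketone carbon, C9 is CHMe and C10 is CMe2. Descriptors quoted with labels, for example (1S,11S), refer to these labels. The target is (1S,3R,4S,5S,6R,9R,11S).
- Assumption: the facial sense of the epoxidation in step 2 is taken from 2,2-dimethyl-2H-chromenes (CMe2 next to a cis, conjugated double bond); if the other enantiomer prevailed, the (S,S) catalyst would be used and nothing else would change.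
- Design of the precursor: the carbene-bearing ester is tert-butyl and the oxygen on C9 is a triethylsilyl ether. A benzyl or alkyl ether at C9 would sit five atoms from the carbene carbon and invite oxonium ylide formation with Stevens or [2,3] shift, and a methyl ester would lactonise onto the free C9 alcohol of step 7.
- Convention: compounds 18–22 are drawn with the C6 and C4 substituents on the exo face (cis to the C3 methyl and C5 hydrogen). Epimers at C4 or C6 formed in step 11 are carried along and converge in step 15.

Step 1
Reactants: 1 (R)-(−)-carvone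
Product: 4 eucarvone, via carvone hydrobromide 2 (not isolated), via car-3-en-2-one 3 (not isolated)
Conditions: HBr (33% in AcOH), 0 °C; then KOH, MeOH, 65 °C
Reagents that add atoms: none
Why: Markovnikov addition of HBr to the isopropenyl group, base-induced 1,3-elimination to the carenone and base-mediated opening of its cyclopropane through the dienolate (the classical eucarvone rearrangement) should give the achiral dienone, so no stereocenter needs control here.

Step 2
Reactants: 4 eucarvone
Product: 5 eucarvone 1,11-epoxide (C1 R; C11 S)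
Conditions: (R,R)-N,N'-bis(3,5-di-tert-butylsalicylidene)-1,2-cyclohexanediaminomanganese chloride (5 mol %), 4-phenylpyridine N-oxide, NaOCl (aq, pH 11.3), CH2Cl2, 0 °C
Reagents that add atoms: sodium hypochlorite, [Na+].[O-]Cl
Why: Jacobsen–Katsuki epoxidation, in which the electrophilic oxomanganese species should attack the cis-disubstituted, diene-conjugated C1=C11 bond flanked by CMe2 and leave the ketone-deactivated C2=C3 bond, the salen ligand choosing the face that gives C1 (R) and C11 (S).

Step 3
Reactants: 5 eucarvone 1,11-epoxide
Product: 6 (1S,11S)-trans-diol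
Conditions: HClO4 (cat.), THF/H2O, 0 °C to rt
Reagents that add atoms: water, O
Why: Acid-catalysed anti opening of the vinyl epoxide, in which water should attack the allylic, unhindered C1 with inversion while the neopentyl C11–O bond stays, so the trans-diol forms and the enantiomeric purity is kept.

Step 4
Reactants: 6 (1S,11S)-trans-diol
Product: 7 bis(tert-butyldimethylsilyl) ether of 6
Conditions: t-BuMe2SiOTf, 2,6-lutidine, CH2Cl2, 0 °C to rt
Reagents that add atoms: tert-butyldimethylsilyl triflate, CC(C)(C)[Si](C)(C)OS(=O)(=O)C(F)(F)F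
Why: Silyl triflate silylation protects both secondary alcohols, including the hindered C11–OH next to CMe2, and touches no stereocenter.

Step 5
Reactants: 7 bis-silyl enone; 8 tert-butyl bromoacetate
Product: 9 C5-alkylated enone (5S; side chain trans to the C11 silyloxy group)
Conditions: LiN(i-Pr)2, THF, −78 °C; then 8, DMPU, −78 to −40 °C
Reagents that add atoms: none
Why: Kinetic α'-deprotonation at C5 (the only enolisable CH2) and SN2 alkylation of the cross-conjugated lithium dienolate with the reactive bromoacetate, as in α'-alkylations of isophorone, should place the new chain anti to the neighbouring pseudoaxial C11 silyloxy group, which sets C5 (S) with the chain trans to C11–O and cis to C1–O.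

Step 6
Reactants: 9 C5-alkylated enone
Product: 11 enol triflate (C4–OTf; C3=C4), via triethylsilyl enol ether 10 (not isolated)
Conditions: Et3SiH, RhCl(PPh3)3 (2 mol %), PhMe, 60 °C; solvent exchange; then CsF, PhNTf2, DME, rt
Reagents that add atoms: N-phenylbis(trifluoromethanesulfonimide), O=S(=O)(N(c1ccccc1)S(=O)(=O)C(F)(F)F)C(F)(F)F
Why: Rhodium-catalysed 1,4-hydrosilylation with a monohydrosilane gives the regiodefined tetrasubstituted silyl enol ether (hydride goes to C2, so no carbanion arises next to the C1 silyloxy group), and fluoride-triggered O-sulfonylation of the released enolate by PhNTf2 fixes the double bond at C3=C4 without touching C5 or the ester.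

Step 7
Reactants: 11 enol triflate; 12 (tributylstannyl)methanol
Product: 13 allylic alcohol (C4–CH2OH)
Conditions: Pd(PPh3)4 (10 mol %), LiCl, 1,4-dioxane, 95 °C
Reagents that add atoms: none
Why: Stille coupling of the alkenyl triflate with the hydroxymethylstannane, aided by chloride, installs C9 on C4 with the double bond held at C3=C4, and the tert-butyl ester keeps the new δ-hydroxy ester from lactonising.

Step 8
Reactants: 13 allylic alcohol
Product: 14 triethylsilyl ether of 13
Conditions: Et3SiCl, imidazole, CH2Cl2, 0 °C
Reagents that add atoms: chlorotriethylsilane, CC[Si](Cl)(CC)CC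
Why: Standard silylation of the primary allylic alcohol gives an ether whose oxygen is a poor donor and carries no group prone to Stevens or [2,3] shift, which disfavours oxonium ylide formation with the C6 carbene of step 10.

Step 9
Reactants: 14 triethylsilyl ether
Product: 16 tert-butyl diazo ester (diazo on C6), via α-trifluoroacetyl ester 15 (not isolated)
Conditions: LiN(i-Pr)2, THF, −78 °C; CF3CO2CH2CF3; then 4-acetamidobenzenesulfonyl azide, Et3N, MeCN, rt
Reagents that add atoms: 4-acetamidobenzenesulfonyl azide, CC(=O)Nc1ccc(cc1)S(=O)(=O)N=[N+]=[N-]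
Why: Detrifluoroacetylative diazo transfer (a deacylative Regitz-type transfer), in which Claisen trifluoroacetylation of the ester lithium enolate activates C6 and the sulfonyl azide then delivers N2 with loss of the trifluoroacetyl group as the N-acyl sulfonamide, while the non-enolisable C5 keeps its configuration.

Step 10
Reactants: 16 tert-butyl diazo ester
Product: 17 bicyclo[1.1.0]butane tert-butyl ester
Conditions: Rh2(O2CCPh3)4 (1 mol %), CH2Cl2, −78 °C, slow addition of 16; filtration through basic alumina
Reagents that add atoms: none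
Why: Rh2(O2CCPh3)4 extrudes N2 from 16 to give an electrophilic rhodium carbene at C6, which the electron-rich tetrasubstituted C3=C4 bond attacks asynchronously (C6–C4 first, positive charge on the tertiary C3) before the rhodium-bound carbon closes onto C3. The closest known reaction type is the dirhodium-catalysed intramolecular cyclopropanation of tert-butyl 2-diazopent-4-enoates to bicyclo[1.1.0]butane-1-carboxylates, of which 16 is a ring-embedded member (C7, C6, C5, C4=C3). Ring C4–C5–C6 closes in a 3-exo-trig sense on the alkene and ring C3–C4–C6 by collapse of the C6–Rh bond onto the developing cation at C3, the two three-membered rings sharing the new central bond C4–C6. C3, C4 and C6 are set by the C5 stereocenter alone, because the one-carbon tether lets C6 reach only the alkene face cis to it; this puts C2 and C10 endo on the wings and leaves the C3 methyl and C5 hydrogen exo. The step needs chemoselectivity for cyclopropanation over 1,2-hydride shift from C5, allylic C–H insertion at C2 and oxonium ylide formation; low temperature, slow addition, the bulky triphenylacetate ligands, the tert-butyl ester and the weakly basic silyl ethers should secure it. Allylic 1,2-strain with the C4 silyloxymethyl group should hold the C5 side chain pseudoaxial over the π face, which is the geometry the closure requires.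

Step 11
Reactants: 17 bicyclo[1.1.0]butane tert-butyl ester
Product: 18 cyclobutane tert-butyl ester
Conditions: H2 (1 atm), Pd/C (10%), K2CO3, EtOAc, rt
Reagents that add atoms: none
Why: Catalytic hydrogenolysis of the strained, ester-conjugated central σ bond of a bicyclo[1.1.0]butane to the cyclobutane is a classical strain-release reaction that leaves the silyl ethers and the ester untouched, and the C4 and C6 configurations formed here are not relied upon because both centres are equilibrated in step 15.

Step 12
Reactants: 18 cyclobutane tert-butyl ester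
Product: 20 carboxylic acid, via trimethylsilyl ester 19 (not isolated)
Conditions: Me3SiOTf, 2,6-lutidine, CH2Cl2, 0 °C; then aqueous work-up (pH 5)
Reagents that add atoms: none
Why: Silyl triflate-mediated cleavage of the tert-butyl ester (O-silylation and loss of isobutene) gives the trimethylsilyl ester, which is hydrolysed on work-up, under the usual conditions for removing tert-butyl esters in the presence of silyl ethers.

Step 13
Reactants: 20 carboxylic acid
Product: 21 methyl ketone
Conditions: MeLi (3 equiv), Et2O, 0 °C; inverse quench into cold aq HCl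
Reagents that add atoms: methyllithium, [Li]C
Why: Addition of methyllithium to the lithium carboxylate gives a stable dilithium gem-diolate that releases the methyl ketone only on quenching (the carboxylic acid to methyl ketone synthesis), which brings in C8.

Step 14
Reactants: 21 methyl ketone
Product: 22 keto aldehyde
Conditions: (COCl)2, DMSO, CH2Cl2, −78 to −30 °C; then Et3N, −78 °C to rt
Reagents that add atoms: none
Why: Under Swern conditions a primary triethylsilyl ether is cleaved by the chlorosulfonium reagent and oxidised directly to the aldehyde while secondary tert-butyldimethylsilyl ethers stay, so deprotection and oxidation at C9 are one operation.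

Step 15
Reactants: 22 keto aldehyde
Product: 24 tricyclic enone, via aldol adduct 23 (not isolated)
Conditions: KOH, MeOH/THF, rt to 50 °C, 0.01 M
Reagents that add atoms: none
Why: Intramolecular aldol condensation (6-enolexo-exo-trig addition of the methyl ketone enolate carbon C8 to the C9 aldehyde, then E1cB dehydration), in which C4 and C6 are both α to a carbonyl group and epimerise under the basic conditions while only the isomer with C7 and C9 cis on the exo face can close the bicyclo[3.1.1]heptenone, so the C4 and C6 configurations of the target are set here under thermodynamic and geometric control.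

Step 16
Reactants: 24 tricyclic enone
Product: 25 C9-methyl ketone
Conditions: Me2CuLi (from MeLi and CuI), Et2O, −78 to −20 °C; aqueous work-up
Reagents that add atoms: lithium dimethylcuprate, [Li+].C[Cu-]C
Why: Conjugate addition of the Gilman cuprate to a bicyclo[3.1.1]hept-3-en-2-one, as known for verbenone-type enones, should deliver the methyl group to C9 from the side of the C5–H bridge and away from the C3 bridge whose methyl group overhangs the enone, which gives C9 (R).

Step 17
Reactants: 25 C9-methyl ketone
Product: 26 diol ketone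
Conditions: HF (48% aq), MeCN, rt
Reagents that add atoms: none
Why: Fluoride-mediated cleavage of both silyl ethers, aqueous HF being effective for the hindered C11 ether, under conditions to which the ketone, the cyclobutane and all stereocenters are inert.

Step 18
Reactants: 26 diol ketone; 27 angelic acid
Product: 28 C1 mono-angelate (C11 hydroxyl free)
Conditions: 27 (1.2 equiv), 2,4,6-trichlorobenzoyl chloride (1.2 equiv), Et3N, PhMe, rt; then 26, PhMe, 60 °C
Reagents that add atoms: none
Why: Yamaguchi-type esterification through the mixed anhydride of angelic acid, run without a nucleophilic amine catalyst so that the (Z)-2-methylbut-2-enoyl group is not isomerised to the tiglate, should acylate with retention the C1 hydroxyl, which is flanked by the C2 methylene and is more accessible than the C11 hydroxyl next to the quaternary C10; any C11 monoester or diester formed alongside is carried on and converges in step 19.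

Step 19
Reactants: 28 C1 mono-angelate; 27 angelic acid
Product: 29 target diangelate
Conditions: 27 (4 equiv), 2,4,6-trichlorobenzoyl chloride (4 equiv), Et3N, PhMe, rt; then 28, PhMe, 90 °C
Reagents that add atoms: none
Why: The same mixed-anhydride esterification, now with excess reagent and at higher temperature, should acylate the remaining hindered C11 hydroxyl with retention and without Z-to-E isomerisation, the ketone and the first angelate being inert to these non-nucleophilic conditions.

Compound list
1 | (R)-(−)-carvone, (5R)-2-methyl-5-(prop-1-en-2-yl)cyclohex-2-en-1-one | CC1=CC[C@H](CC1=O)C(C)=C | starting material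
2 | carvone hydrobromide, (5R)-5-(2-bromopropan-2-yl)-2-methylcyclohex-2-en-1-one | CC1=CC[C@H](CC1=O)C(C)(C)Br | intermediate (not isolated)
3 | (1S,6R)-car-3-en-2-one, 3,7,7-trimethylbicyclo[4.1.0]hept-3-en-2-one | CC1=CC[C@@H]2[C@H](C1=O)C2(C)C | intermediate (not isolated)
4 | eucarvone, 2,6,6-trimethylcyclohepta-2,4-dien-1-one (achiral) | CC1=CC=CC(C)(C)CC1=O | intermediate
5 | eucarvone 1,11-epoxide, (1R,7S)-3,6,6-trimethyl-8-oxabicyclo[5.1.0]oct-2-en-4-one (label C1 R, C11 S) | O=C1C(C)=C[C@H]2O[C@H]2C(C)(C)C1 | intermediate
6 | (4S,5S)-4,5-dihydroxy-2,6,6-trimethylcyclohept-2-en-1-one (label 1S,11S; trans-diol) | O=C1C(C)=C[C@H](O)[C@@H](O)C(C)(C)C1 | intermediate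
7 | (4S,5S)-4,5-bis(tert-butyldimethylsilyloxy)-2,6,6-trimethylcyclohept-2-en-1-one | O=C1C(C)=C[C@H](O[Si](C)(C)C(C)(C)C)[C@@H](O[Si](C)(C)C(C)(C)C)C(C)(C)C1 | intermediate
8 | tert-butyl bromoacetate | BrCC(=O)OC(C)(C)C | starting material
9 | enone 7 carrying CH2CO2t-Bu on C5; label (1S,5S,11S); side chain trans to C11–O and cis to C1–O | O=C1C(C)=C[C@H](O[Si](C)(C)C(C)(C)C)[C@@H](O[Si](C)(C)C(C)(C)C)C(C)(C)[C@@H]1CC(=O)OC(C)(C)C | intermediate
10 | triethylsilyl enol ether: C4–OSiEt3, C3=C4, C2H2; label (1S,5S,11S) | CC(C)(C)[Si](C)(C)O[C@H]1CC(C)=C(O[Si](CC)(CC)CC)[C@@H](CC(=O)OC(C)(C)C)C(C)(C)[C@@H]1O[Si](C)(C)C(C)(C)C | intermediate (not isolated)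
11 | enol triflate: C4–OSO2CF3, C3=C4; label (1S,5S,11S) | CC(C)(C)[Si](C)(C)O[C@H]1CC(C)=C(OS(=O)(=O)C(F)(F)F)[C@@H](CC(=O)OC(C)(C)C)C(C)(C)[C@@H]1O[Si](C)(C)C(C)(C)C | intermediate
12 | (tributylstannyl)methanol | OC[Sn](CCCC)(CCCC)CCCC | starting material
13 | allylic alcohol: C4–CH2OH (C9), C3=C4; label (1S,5R,11S) | CC(C)(C)[Si](C)(C)O[C@H]1CC(C)=C(CO)[C@@H](CC(=O)OC(C)(C)C)C(C)(C)[C@@H]1O[Si](C)(C)C(C)(C)C | intermediate
14 | triethylsilyl ether of 13: C4–CH2OSiEt3; label (1S,5R,11S) | CC(C)(C)[Si](C)(C)O[C@H]1CC(C)=C(CO[Si](CC)(CC)CC)[C@@H](CC(=O)OC(C)(C)C)C(C)(C)[C@@H]1O[Si](C)(C)C(C)(C)C | intermediate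
15 | α-trifluoroacetyl ester: C6 bears COCF3 and CO2t-Bu (C6 epimers and enol form) | CC(C)(C)[Si](C)(C)O[C@H]1CC(C)=C(CO[Si](CC)(CC)CC)[C@@H](C(C(=O)C(F)(F)F)C(=O)OC(C)(C)C)C(C)(C)[C@@H]1O[Si](C)(C)C(C)(C)C | intermediate (not isolated)
16 | key precursor: cycloheptene with C3 methyl, C4 CH2OSiEt3, tert-butyl diazoacetate carbon C6 on C5, C1 and C11 OSiMe2t-Bu; label (1S,5R,11S) | CC(C)(C)[Si](C)(C)O[C@H]1CC(C)=C(CO[Si](CC)(CC)CC)[C@@H](C(=[N+]=[N-])C(=O)OC(C)(C)C)C(C)(C)[C@@H]1O[Si](C)(C)C(C)(C)C | intermediate
17 | key product: bicyclo[1.1.0]butane (tricyclo[5.1.0.0(2,8)]octane skeleton) with central bond C4–C6, wings C3 and C5 joined endo,endo by C2–C1–C11–C10, C6 CO2t-Bu, C4 CH2OSiEt3, C3 methyl and C5 H exo; label (1S,3R,4R,5R,6S,11S) | CC(C)(C)[Si](C)(C)O[C@H]1C[C@]2(C)[C@]3(CO[Si](CC)(CC)CC)[C@@H]([C@]23C(=O)OC(C)(C)C)C(C)(C)[C@@H]1O[Si](C)(C)C(C)(C)C | intermediate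
18 | cyclobutane (bicyclo[4.1.1]octane skeleton): C6 CO2t-Bu and C4 CH2OSiEt3 on the exo face, cis to C3 methyl and C5 H; label (1S,3R,4S,5S,6R,11S) | CC(C)(C)[Si](C)(C)O[C@H]1C[C@]2(C)[C@@H](CO[Si](CC)(CC)CC)[C@@H]([C@H]2C(=O)OC(C)(C)C)C(C)(C)[C@@H]1O[Si](C)(C)C(C)(C)C | intermediate
19 | trimethylsilyl ester corresponding to 18 | CC(C)(C)[Si](C)(C)O[C@H]1C[C@]2(C)[C@@H](CO[Si](CC)(CC)CC)[C@@H]([C@H]2C(=O)O[Si](C)(C)C)C(C)(C)[C@@H]1O[Si](C)(C)C(C)(C)C | intermediate (not isolated)
20 | carboxylic acid (C6–CO2H); label (1S,3R,4S,5S,6R,11S) | CC(C)(C)[Si](C)(C)O[C@H]1C[C@]2(C)[C@@H](CO[Si](CC)(CC)CC)[C@@H]([C@H]2C(=O)O)C(C)(C)[C@@H]1O[Si](C)(C)C(C)(C)C | intermediate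
21 | methyl ketone (C6–C7(=O)–C8H3), C4–CH2OSiEt3; label (1S,3R,4S,5S,6R,11S) | CC(C)(C)[Si](C)(C)O[C@H]1C[C@]2(C)[C@@H](CO[Si](CC)(CC)CC)[C@@H]([C@H]2C(C)=O)C(C)(C)[C@@H]1O[Si](C)(C)C(C)(C)C | intermediate
22 | keto aldehyde (C4–C9HO, C6–COCH3); label (1S,3R,4S,5S,6R,11S) | CC(C)(C)[Si](C)(C)O[C@H]1C[C@]2(C)[C@@H](C=O)[C@@H]([C@H]2C(C)=O)C(C)(C)[C@@H]1O[Si](C)(C)C(C)(C)C | intermediate
23 | aldol adduct: tricyclic β-hydroxy ketone, C9–OH (either C9 epimer) | CC(C)(C)[Si](C)(C)O[C@H]1C[C@]2(C)[C@@H]3[C@@H]([C@H]2C(=O)CC3O)C(C)(C)[C@@H]1O[Si](C)(C)C(C)(C)C | intermediate (not isolated)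
24 | tricyclic enone (C7=O, C8=C9) on the tricyclo[5.4.0.0(2,8)]undecane skeleton; label (1S,3R,4S,5S,6R,11S) | CC(C)(C)[Si](C)(C)O[C@H]1C[C@]2(C)[C@@H]3[C@@H]([C@H]2C(=O)C=C3)C(C)(C)[C@@H]1O[Si](C)(C)C(C)(C)C | intermediate
25 | C9-methyl ketone, bis(tert-butyldimethylsilyl) ether; label (1S,3R,4S,5S,6R,9R,11S) | CC(C)(C)[Si](C)(C)O[C@H]1C[C@]2(C)[C@@H]3[C@@H]([C@H]2C(=O)C[C@H]3C)C(C)(C)[C@@H]1O[Si](C)(C)C(C)(C)C | intermediate
26 | diol ketone; label (1S,3R,4S,5S,6R,9R,11S) | O[C@H]1C[C@]2(C)[C@@H]3[C@@H]([C@H]2C(=O)C[C@H]3C)C(C)(C)[C@@H]1O | intermediate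
27 | angelic acid, (2Z)-2-methylbut-2-enoic acid | C/C=C(/C)C(O)=O | starting material
28 | C1 mono-angelate: C1 O-[(2Z)-2-methylbut-2-enoyl], C11 hydroxyl free; label (1S,3R,4S,5S,6R,9R,11S) | C/C=C(/C)C(=O)O[C@H]1C[C@]2(C)[C@@H]3[C@@H]([C@H]2C(=O)C[C@H]3C)C(C)(C)[C@@H]1O | intermediate
29 | CNP0109825.1: 3,3,7,11-tetramethyl-9-oxotricyclo[5.4.0.0(2,8)]undecane-4,5-diyl bis[(2Z)-2-methylbut-2-enoate]; label (1S,3R,4S,5S,6R,9R,11S) | C/C=C(/C)C(=O)O[C@H]1C[C@]2(C)[C@@H]3[C@@H]([C@H]2C(=O)C[C@H]3C)C(C)(C)[C@@H]1OC(=O)/C(C)=C\C | target

Total step count: 19. Longest linear sequence: 19 steps, from carvone 1 to 29.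

Steps most likely to fail

1. Step 10, carbene addition. The 1,2-shift of the tertiary allylic hydrogen on C5 to the carbene carbon (giving a conjugated dienoate), allylic C–H insertion at C2 or attack of an ether oxygen may outrun closure onto the hindered tetrasubstituted double bond. The fallback avoids a carbene at C6 altogether and sets out from 16. Warming 16 in the dark (PhMe, 80 °C) should bring about the intramolecular 1,3-dipolar cycloaddition of the diazo ester across C3=C4 on the only face the tether allows. C6 bonds to C4 and the terminal nitrogen to C3, giving the cyclopropane-fused 1-pyrazoline F1 (a 2,3-diazabicyclo[3.1.0]hex-2-ene unit). Photolysis of F1 (350 nm, Et2O, −40 °C) extrudes N2, and the 1,3-diradical at C6 and C3 closes to the bicyclo[1.1.0]butane, which is the established pyrazoline route to bicyclobutanes. The sequence returns to the route at 17.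

2. Step 11, hydrogenolysis of the central bond. Adsorption of the fully substituted, concave-shielded C4–C6 bond on the metal may be too slow, or a side bond of the bicyclobutane may be cleaved instead. The fallback replaces the surface reaction by electron transfer in solution and sets out from 17: SmI2, HMPA, t-BuSH and t-BuOH in THF at −78 °C. Reduction of the ester-conjugated central bond opens it to a samarium enolate at C6 and a tertiary radical at C4. The thiol quenches the radical by hydrogen-atom transfer before a second electron can expel the C9 silyloxy group, and the enolate is protonated on work-up. This gives 18 directly as a mixture of C4 and C6 epimers, which step 15 accepts; no new compound is made (F0). The sequence returns to the route at 18.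

3. Step 5, alkylation at C5. Facial discrimination of the flexible seven-membered dienolate by the C11 silyloxy group may be poor, giving both C5 epimers. The fallback replaces substrate control by auxiliary control and sets out from 7. Condensation with (R)-1-amino-2-(methoxymethyl)pyrrolidine (neat, 60 °C) gives the RAMP hydrazone F2. Deprotonation at C5 with LiN(i-Pr)2 (THF, 0 °C) and alkylation of the azaenolate with 8 at −95 °C gives the C5-alkylated hydrazone F3, the auxiliary directing the electrophile to the face that leads to C5 (S). Two-phase hydrolysis with aqueous oxalic acid and Et2O releases the ketone without epimerisation. The sequence returns to the route at 9.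

Further compounds
F1 | step 10 | cyclopropane-fused 1-pyrazoline from 16 (C6–C4 bond, C6–N=N–C3 bridge, cyclopropane C4–C5–C6) | CC(C)(C)[Si](C)(C)O[C@H]1C[C@@]2(C)N=N[C@@]3(C(=O)OC(C)(C)C)[C@@H](C(C)(C)[C@@H]1O[Si](C)(C)C(C)(C)C)[C@@]23CO[Si](CC)(CC)CC
F0 | step 11 | none | none
F2 | step 5 | RAMP hydrazone of enone 7 (C=N geometry not fixed) | COC[C@H]1CCCN1N=C1C(C)=C[C@H](O[Si](C)(C)C(C)(C)C)[C@@H](O[Si](C)(C)C(C)(C)C)C(C)(C)C1
F3 | step 5 | C5-alkylated RAMP hydrazone (C5 S; C=N geometry not fixed) | COC[C@H]1CCCN1N=C1C(C)=C[C@H](O[Si](C)(C)C(C)(C)C)[C@@H](O[Si](C)(C)C(C)(C)C)C(C)(C)[C@@H]1CC(=O)OC(C)(C)C
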